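## Analysis of the target

Locants C1–C26 and O18 follow the atom order of the target SMILES and are used for every compound below.

- Target 37 is a 5-8-6-5 tetracarbocycle (rings A–D) of 25 carbons whose only heteroatom is the C17 hydroxyl.
- It has eight stereocentres in three clusters: C5/C25 on ring A (hydrogens cis, so the C4 branch and the C26 methyl are cis); C9/C22 at the trans B/C fusion; and C11/C19 at the trans C/D fusion together with C12 (isopropyl trans to C10) and C17 (hydroxyl cis to the angular C20 methyl).
- In the chair of ring C every carbon substituent is equatorial except the axial C20 methyl. C9 and C22 are therefore thermodynamic positions once C11 and C19 exist.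
- The ring A pair is contra-thermodynamic next to a C6 carbonyl, and it is separated from the other centres by a flat tetrasubstituted alkene, so it cannot be relayed from them.
- The C6=C7 alkene is exocyclic to ring A and ring-cis inside the eight-membered ring B. The C1=C2 methylene can migrate into ring B under acid, and both alkenes limit the use of late hydrogenation and strong acid.
- The difficulty lies in an eight-membered ring that carries a tetrasubstituted alkene of fixed geometry, in the quaternary C19 flanked by stereocentres, and in three stereo-clusters that do not communicate.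
- The strategy rests on ring D (C11, C12, C16, C17, C19). With C17 as a ketone, C16 is its α-carbon and C12 is a methylene of an isobutyl group on C11. The two are 1,5-related across the trans-diequatorial substituents of C19 and C11, so ring D can be closed last at C12–C16 by carbenoid C–H insertion.

## Retrosynthetic reasoning

**C17–O and C1=C2.** The carbinol of 37 is taken back to the C17 ketone of 36, and the methylene of 36 to the C2 ketone of 35. Both operations come last because a C2 carbonyl is wanted during ring D formation: it deactivates the C22–H bond and keeps a reactive alkene away from the carbenoid. Forward, a Wittig methylenation has to choose the cyclooctanone C2 over the neopentyl cyclopentanone C17, and hydride has to reach C17 from the face opposite the C20 methyl.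

**C12–C16.** Ring D of 35 is opened between C12 and C16, which leads to diazoketone 34 with its acyl group on C19 and isobutyl group on C11. Cutting here, and not at C16–C17 or C11–C12, means that the trans C/D fusion and the quaternary C19 are never made by a ring closure; only C12 is new. Forward, the metal carbenoid from 34 has to insert into one C12–H bond in the five-membered mode.

**C16–C17.** 34 is cut into keto acid 30 and the one-carbon diazo reagent 31. The forward reaction is acylation through the acid chloride 32.

**C6=C7 and ring B.** Oxidation-level changes relate 30 to the bis(silyl ether) 27. The tetrasubstituted alkene of 27 is cut to the 1,8-diketone 26. This bond is preferred to C2–C3 or C3–C4 because the alkene then forms inside ring B, where only the ring-cis geometry is possible, and ring B closes in the same step. Forward, a McMurry coupling has to proceed without loss of the C5 configuration α to the C6 ketone.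

**C7–C9.** The methyl ketone on C9 of 26 (through 25) is traced to enone 23, and 23 to enol triflate 20 and the two-carbon stannane 21. C9 is a ketone carbon in 19 and can be converted to its C9=C10 triflate. C9 becomes a stereocentre only on hydrogenation and, being α to the methyl ketone, can be equilibrated to the equatorial position. The same hydrogenation frees the C6 hydroxyl so that the ring A ketone is unveiled last.

**C2–C22.** 19 (through 18) is cut into enol silane 8 and aldehyde 17, an aldol disconnection that uses the regiodefined C9=C22 enol ether. This is the convergent step. The stereocentres of rings A and C come from the two enantiopure fragments, so no induction across the future alkene is needed. The carbinol configuration at C2 is irrelevant.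

**Ring C.** 8 comes from aldehyde 6 by reduction and silylation. The cyclohexene of 6 is cut at C10–C11 and C19–C21 into diene 2 and enal 5 (Diels–Alder). With the dienophile bond at C19=C11, the quaternary C19 and C11 form together, and their relationship (C20 methyl cis to isobutyl) is simply the E geometry of 5. The oxygen of 2 ends on C9, where it is needed. 5 is cut at its double bond into 3 and 4; 2 comes from 1.

**Ring A.** 17 is traced through 16 and 15 to allylic alcohol 14 and enone 13. The cis C4/C26 relationship is not accessible by enolate alkylation. It is made instead by syn addition of hydrogen to C5=C25, directed by the C6 hydroxyl, whose configuration comes from an enantioselective ketone reduction. 13 is cut at C4–C5 into iodoenone 10 and vinyl acetal 11; 10 comes from 9.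

## Alternatives that were turned down

**Alternative 1:** The disconnection is C4–C5 of ring B, traced to a cyclobutane in which C2 and C7 are still bonded (ring expansion from four to eight).
- Forward key step: the potassium C2 alkoxide, with the C3=C4 vinyl group on C2 and the ring A cyclopentene on C7, undergoes an anionic oxy-Cope shift. C4–C5 forms, C2–C7 breaks, and protonation of the C2 enolate gives the AB cyclooctenone A1.
- In favour: strain release and alkoxide acceleration make the shift easy. One pericyclic step delivers ring B, the C2 ketone, the ring-cis C6=C7 alkene and C5.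
- Against: A1 is only half of the molecule. Rings C and D, with quaternary C19, C11 and C12, would have to be annulated onto a flexible cyclooctenone from the C10 ether and the C22 methylene, with C19 and C11 under remote substrate control. The cyclobutane needs a cis pair made of a tertiary alkoxide carbon and a fully substituted C7. Which face of the cyclopentene reaches C4 depends on a rotamer preference set only by the C25 methyl.
- Comparison: on ring B and the alkene this route is stronger than the McMurry closure of 26, which carries an epimerisable C5. The chosen strategy instead brings ring C in as an enantiopure block made in one cycloaddition and leaves only C12 to the final ring closure, with fewer steps after the eight-membered ring exists.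

**Alternative 2:** The disconnection is C3–C4 of ring B, with the C1=C2 methylene created at the same time.
- Forward key step: Me2AlCl activates a C4 aldehyde on C5, and an isopropenyl group on C22 reacts as the ene (type-2 intramolecular carbonyl-ene). C3 bonds to C4 and a C1 hydrogen goes to oxygen, giving the tetracyclic alcohol A2.
- In favour: the exocyclic methylene appears without any late ketone olefination. On this point the route is stronger than the chosen one, which must differentiate two ketones in 35. The Lewis acid is mild.
- Against: the C4 hydroxyl is absent from the target and costs a deoxygenation next to two alkenes. Type-2 ene closures are favourable for six- and seven-membered rings but entropically poor for eight. The aldehyde sits on C5, which is allylic to C6=C7 and α-epimerisable under Lewis acid. The C6=C7 alkene would have to be made stereodefined in an acyclic setting, and the complete C/D unit with C12 and C17 carried through a long linear sequence.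
- Comparison: the chosen strategy lets ring formation fix the alkene geometry and creates C12 late on a rigid chair, at the price of the final Wittig step.

**Alternative 3:** The disconnection is C5–C6 of ring A, formed by a 1,2-shift from a 6-7 fused skeleton in which C5 is bonded to C7.
- Forward key step: ionisation of an equatorial C6 mesylate with anti-periplanar migration of C5 from C7 to C6. The six-membered ring contracts to ring A, the seven-membered ring expands to ring B, and the C7 cation loses the C6 hydrogen to give A3.
- In favour: 6-7 frameworks are easier to assemble than 5-8 ones. One step creates both ring sizes and the ring-cis tetrasubstituted alkene, and the migrating carbon keeps its configuration.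
- Against: the tertiary C7 cation is generated on a fully elaborated tetracycle. Shifts of C8 or C9, elimination towards C8 or C9 and transannular hydride shifts are near-equivalent pathways. The precursor needs an extra quaternary centre and a correctly oriented mesylate, and the silyl ether is exposed to acid.
- Comparison: this could be shorter to the AB unit than the chosen route. In the chosen key step, however, the chair geometry leaves one accessible C–H bond pair, so the risk is narrower.

Key step: step 23

Assumption (chemistry): the (S)-proline-derived oxazaborolidinium salt of step 3 is assumed to give the (1R,6R) adduct 6; if the sense of induction is the opposite, the mirror-image catalyst is used.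

## Route

Step 1
Reactants: 1 but-3-en-2-one
Product: 2 2-(tert-butyldimethylsilyloxy)buta-1,3-diene
Conditions: TBSOTf, Et3N, Et2O, 0 °C
Reagents that add atoms: tert-butyldimethylsilyl trifluoromethanesulfonate, CC(C)(C)[Si](C)(C)OS(=O)(=O)C(F)(F)F
Why: Soft enolisation and O-silylation of the enone give the 2-silyloxy diene; the tert-butyldimethylsilyl enol ether is chosen because it has to survive the acid catalyst of step 3, borohydride and chromatography.

Step 2
Reactants: 3 3-methylbutanal; 4 2-(triphenylphosphoranylidene)propanal
Product: 5 (E)-2,5-dimethylhex-2-enal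
Conditions: toluene, 90 °C
Reagents that add atoms: none
Why: Wittig olefination with a stabilised formyl ylide should give the E trisubstituted enal, which places the future C20 methyl and the isobutyl chain cis on the C19=C11 dienophile.

Step 3
Reactants: 2 2-(tert-butyldimethylsilyloxy)buta-1,3-diene; 5 (E)-2,5-dimethylhex-2-enal
Product: 6 (1R,6R)-4-(tert-butyldimethylsilyloxy)-1-methyl-6-(2-methylpropyl)cyclohex-3-ene-1-carbaldehyde
Conditions: (3aS)-1-(2-methylphenyl)-3,3-diphenyltetrahydro-1H,3H-pyrrolo[1,2-c][1,3,2]oxazaborole·HNTf2 (15 mol %), CH2Cl2, −78 to −40 °C; Et3N quench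
Reagents that add atoms: none
Why: This is a chiral oxazaborolidinium-catalysed Diels–Alder reaction of an α-substituted enal with a 2-silyloxy diene, in which the donor oxygen ends para to the formyl-bearing carbon (oxygen on C9, enol ether C9=C22). Suprafacial addition carries the E geometry of 5 into the cis C20 methyl/C11 isobutyl pair (C17 trans to isobutyl), and the catalyst-controlled face selection fixes the absolute configuration of C19 and C11.

Step 4
Reactants: 6 (1R,6R)-4-(tert-butyldimethylsilyloxy)-1-methyl-6-(2-methylpropyl)cyclohex-3-ene-1-carbaldehyde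
Product: 7 [(1R,6R)-4-(tert-butyldimethylsilyloxy)-1-methyl-6-(2-methylpropyl)cyclohex-3-en-1-yl]methanol
Conditions: NaBH4, EtOH, 0 °C
Reagents that add atoms: none
Why: Borohydride reduction of the neopentyl aldehyde leaves the silyl enol ether intact and takes C17 to an oxidation level that tolerates the later Lewis acid, enolate, palladium and titanium steps.

Step 5
Reactants: 7 [(1R,6R)-4-(tert-butyldimethylsilyloxy)-1-methyl-6-(2-methylpropyl)cyclohex-3-en-1-yl]methanol
Product: 8 tert-butyl{[(1R,6R)-4-(tert-butyldimethylsilyloxy)-1-methyl-6-(2-methylpropyl)cyclohex-3-en-1-yl]methoxy}dimethylsilane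
Conditions: TBSCl, imidazole, DMF, rt
Reagents that add atoms: tert-butyldimethylsilyl chloride, CC(C)(C)[Si](C)(C)Cl
Why: Standard silylation of the primary alcohol; the same silyl group is later placed on O at C2 so that both are removed together in step 19.

Step 6
Reactants: 9 3-methylcyclopent-2-en-1-one
Product: 10 2-iodo-3-methylcyclopent-2-en-1-one
Conditions: I2, pyridine, CH2Cl2, rt
Reagents that add atoms: iodine, II
Why: α-Iodination of the enone by conjugate addition of pyridine, iodination of the enolate and elimination gives the vinyl iodide needed at C5.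

Step 7
Reactants: 11 2-vinyl-1,3-dioxolane; 10 2-iodo-3-methylcyclopent-2-en-1-one
Product: 13 2-[2-(1,3-dioxolan-2-yl)ethyl]-3-methylcyclopent-2-en-1-one, via alkylborane 12 (not isolated)
Conditions: 9-BBN, THF, 0 °C to rt; then 10, PdCl2(dppf) (5 mol %), AsPh3, Cs2CO3, DMF/THF/H2O, rt
Reagents that add atoms: none
Why: Anti-Markovnikov hydroboration of the vinyl acetal followed by B-alkyl Suzuki–Miyaura coupling with the α-iodoenone attaches C4–C3–C2 to C5, with C2 as a masked aldehyde.

Step 8
Reactants: 13 2-[2-(1,3-dioxolan-2-yl)ethyl]-3-methylcyclopent-2-en-1-one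
Product: 14 (S)-2-[2-(1,3-dioxolan-2-yl)ethyl]-3-methylcyclopent-2-en-1-ol
Conditions: (3aR)-1-methyl-3,3-diphenyltetrahydro-1H,3H-pyrrolo[1,2-c][1,3,2]oxazaborole (15 mol %), BH3·SMe2, THF, −20 °C; MeOH
Reagents that add atoms: none
Why: CBS reduction in which the α-substituted alkene side of the enone acts as the large group, so the (R)-catalyst should deliver the (S)-carbinol at C6; this centre carries the absolute stereochemical information of ring A.

Step 9
Reactants: 14 (S)-2-[2-(1,3-dioxolan-2-yl)ethyl]-3-methylcyclopent-2-en-1-ol
Product: 15 (1S,2S,3S)-2-[2-(1,3-dioxolan-2-yl)ethyl]-3-methylcyclopentan-1-ol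
Conditions: [Ir(cod)(PCy3)(py)]PF6 (5 mol %), H2 (1–10 atm), CH2Cl2, rt
Reagents that add atoms: none
Why: Hydroxyl-directed hydrogenation with the cationic iridium catalyst adds both hydrogens to the tetrasubstituted C5=C25 bond from the face of the C6 hydroxyl. H5 and H25 therefore come out cis, which gives the contra-thermodynamic cis C4/C26 relationship of the target.

Step 10
Reactants: 15 (1S,2S,3S)-2-[2-(1,3-dioxolan-2-yl)ethyl]-3-methylcyclopentan-1-ol
Product: 16 2-{2-[(1S,2S,5S)-2-(benzyloxy)-5-methylcyclopentyl]ethyl}-1,3-dioxolane
Conditions: NaH, BnBr, Bu4NI (cat.), THF/DMF, 0 °C to rt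
Reagents that add atoms: benzyl bromide, BrCc1ccccc1
Why: Williamson benzylation; the benzyl ether keeps C6 at the alcohol level (no epimerisable C5) and is cleaved by the hydrogenation of step 16.

Step 11
Reactants: 16 2-{2-[(1S,2S,5S)-2-(benzyloxy)-5-methylcyclopentyl]ethyl}-1,3-dioxolane
Product: 17 3-[(1S,2S,5S)-2-(benzyloxy)-5-methylcyclopentyl]propanal
Conditions: 1 M HCl, THF, rt
Reagents that add atoms: water, O
Why: Acid hydrolysis of the dioxolane releases the C2 aldehyde; no stereocentre is α to it.

Step 12
Reactants: 8 tert-butyl{[(1R,6R)-4-(tert-butyldimethylsilyloxy)-1-methyl-6-(2-methylpropyl)cyclohex-3-en-1-yl]methoxy}dimethylsilane; 17 3-[(1S,2S,5S)-2-(benzyloxy)-5-methylcyclopentyl]propanal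
Product: 18 (2R,4R,5R)-2-{3-[(1S,2S,5S)-2-(benzyloxy)-5-methylcyclopentyl]-1-hydroxypropyl}-4-[(tert-butyldimethylsilyloxy)methyl]-4-methyl-5-(2-methylpropyl)cyclohexan-1-one (both carbinol epimers at C2)
Conditions: BF3·OEt2, CH2Cl2, −78 °C; aq. NaHCO3
Reagents that add atoms: none
Why: Mukaiyama aldol addition in which the regiodefined enol silane from the cycloaddition reacts only at C22, forming C2–C22 and the C9 ketone. The axial C20 methyl is 1,3 to C22, so the new chain should end equatorial (trans to C20), and this centre can also equilibrate α to the ketone. The C2 carbinol mixture is removed by oxidation in step 20.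

Step 13
Reactants: 18 (2R,4R,5R)-2-{3-[(1S,2S,5S)-2-(benzyloxy)-5-methylcyclopentyl]-1-hydroxypropyl}-4-[(tert-butyldimethylsilyloxy)methyl]-4-methyl-5-(2-methylpropyl)cyclohexan-1-one (both carbinol epimers at C2)
Product: 19 (2R,4R,5R)-2-{3-[(1S,2S,5S)-2-(benzyloxy)-5-methylcyclopentyl]-1-(tert-butyldimethylsilyloxy)propyl}-4-[(tert-butyldimethylsilyloxy)methyl]-4-methyl-5-(2-methylpropyl)cyclohexan-1-one (both C2 epimers)
Conditions: TBSOTf, 2,6-lutidine, CH2Cl2, −78 °C
Reagents that add atoms: tert-butyldimethylsilyl trifluoromethanesulfonate, CC(C)(C)[Si](C)(C)OS(=O)(=O)C(F)(F)F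
Why: Silylation of the aldol hydroxyl prevents retro-aldol cleavage and keeps C2 at the alcohol level, so that only two ketones are present in the carbonyl coupling of step 18.

Step 14
Reactants: 19 (2R,4R,5R)-2-{3-[(1S,2S,5S)-2-(benzyloxy)-5-methylcyclopentyl]-1-(tert-butyldimethylsilyloxy)propyl}-4-[(tert-butyldimethylsilyloxy)methyl]-4-methyl-5-(2-methylpropyl)cyclohexan-1-one (both C2 epimers)
Product: 20 enol triflate of 19 with C9(OTf)=C10 (all stereocentres as in 19)
Conditions: KHMDS, THF, −78 °C; then PhNTf2, −78 to 0 °C
Reagents that add atoms: N-phenylbis(trifluoromethanesulfonimide), O=S(=O)(N(c1ccccc1)S(=O)(=O)C(F)(F)F)C(F)(F)F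
Why: Kinetic deprotonation should occur at the methylene C10 and not at the tertiary C22, which also avoids β-elimination of the C2 silyloxy group; O-triflation then fixes the enolate as the C9=C10 triflate.

Step 15
Reactants: 20 enol triflate of 19 with C9(OTf)=C10 (all stereocentres as in 19); 21 tributyl(1-ethoxyvinyl)stannane
Product: 23 enone with acetyl (C7 and C8) on C9 and C9=C10 (other centres as in 19), via ethoxydiene 22 (not isolated)
Conditions: Pd(PPh3)4 (5 mol %), LiCl, THF, 65 °C; then aq. oxalic acid, THF, 0 °C
Reagents that add atoms: water, O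
Why: Stille coupling of the enol triflate with the acetyl-anion equivalent forms C7–C9, and mild hydrolysis of the enol ether gives the conjugated methyl ketone without loss of the silyl ethers.

Step 16
Reactants: 23 enone with acetyl (C7 and C8) on C9 and C9=C10 (other centres as in 19)
Product: 25 methyl ketone with equatorial acetyl on C9 and free C6 hydroxyl (C9 trans to the C22 chain and cis to C20), via C9-epimeric keto alcohols 24 (not isolated)
Conditions: H2 (1 atm), Pd/C, EtOAc, rt; filter; then NaOMe (cat.), MeOH, rt
Reagents that add atoms: none
Why: Heterogeneous hydrogenation saturates the conjugated C9=C10 bond and cleaves the benzyl ether in one operation. Base equilibration α to the methyl ketone should then put the acetyl group equatorial, because the chair is held by the equatorial isobutyl, silyloxymethyl and C22 substituents.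

Step 17
Reactants: 25 methyl ketone with equatorial acetyl on C9 and free C6 hydroxyl (C9 trans to the C22 chain and cis to C20)
Product: 26 1,8-diketone with C6 cyclopentanone and C7 methyl ketone (C4 branch and C26 methyl cis on ring A)
Conditions: DMP, NaHCO3, CH2Cl2, 0 °C to rt
Reagents that add atoms: none
Why: Buffered Dess–Martin oxidation unveils the ring A ketone under non-epimerising conditions directly before it is consumed, so the cis-2,3-disubstituted cyclopentanone has the shortest possible lifetime.

Step 18
Reactants: 26 1,8-diketone with C6 cyclopentanone and C7 methyl ketone (C4 branch and C26 methyl cis on ring A)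
Product: 27 ABC tricycle with C6=C7 in ring B and silyl ethers on O at C2 (both epimers) and on O at C17
Conditions: TiCl3(DME)1.5, Zn–Cu couple, DME, reflux, slow addition of 26 at high dilution
Reagents that add atoms: none
Why: Intramolecular McMurry coupling of the two ketones forms the tetrasubstituted C6=C7 bond and closes ring B; the eight-membered ring allows only the ring-cis alkene. The trans-diequatorial, gauche arrangement of the C9 acetyl and C22 chain brings the carbonyls together and gives the trans B/C fusion.

Step 19
Reactants: 27 ABC tricycle with C6=C7 in ring B and silyl ethers on O at C2 (both epimers) and on O at C17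
Product: 28 ABC-ring diol with hydroxyls on C2 (both epimers) and C17
Conditions: TBAF, THF, rt to 50 °C; aq. NH4Cl
Reagents that add atoms: none
Why: Fluoride cleaves both silyl ethers in one operation; C5 is now allylic and no longer epimerisable.

Step 20
Reactants: 28 ABC-ring diol with hydroxyls on C2 (both epimers) and C17
Product: 29 ABC-ring keto aldehyde (C2 ketone and C17 aldehyde)
Conditions: DMP, NaHCO3, CH2Cl2, rt
Reagents that add atoms: none
Why: Dess–Martin oxidation converts both alcohols and merges the C2 epimers. C22, now α to the ketone, should stay in the trans-fused arrangement, because its epimer would place C2 syn-axial to the C20 methyl.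

Step 21
Reactants: 29 ABC-ring keto aldehyde (C2 ketone and C17 aldehyde)
Product: 30 ABC-ring keto acid (C2 ketone and C17 carboxylic acid)
Conditions: NaClO2, NaH2PO4, 2-methylbut-2-ene, t-BuOH/H2O, rt
Reagents that add atoms: sodium chlorite, [Na+].[O-]Cl=O
Why: Pinnick oxidation takes the non-enolisable neopentyl aldehyde to the acid; the alkene scavenger protects the tetrasubstituted C6=C7 bond from hypochlorite.

Step 22
Reactants: 30 ABC-ring keto acid (C2 ketone and C17 carboxylic acid); 31 (trimethylsilyl)diazomethane
Product: 34 ABC-ring diazoketone with diazoacetyl on C19 and isobutyl on C11 and C2 ketone, via acyl chloride 32 (not isolated), via silyl diazoketone 33 (not isolated)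
Conditions: 1-chloro-N,N,2-trimethylprop-1-en-1-amine, CH2Cl2, 0 °C to rt; then 31, Et3N, MeCN/THF, 0 °C to rt; aqueous work-up
Reagents that add atoms: none
Why: The α-chloroenamine forms the hindered acid chloride without free HCl, which spares the tetrasubstituted alkene. Acylation of the diazo reagent forms C16–C17 and the silyl group is lost on work-up; C19 is quaternary, so no ketene can form.

Step 23
Reactants: 34 ABC-ring diazoketone with diazoacetyl on C19 and isobutyl on C11 and C2 ketone
Product: 35 tetracyclic C2,C17-diketone (ring D closed; isopropyl on C12 trans to C10)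
Conditions: Rh2(OAc)4 (1 mol %), CH2Cl2, rt, slow addition of 34 at high dilution
Reagents that add atoms: none
Why: Rh2(OAc)4 decomposes the diazoketone with loss of N2 to an electrophilic rhodium carbenoid at C16, which inserts into a C12–H bond of the neighbouring isobutyl group through a three-centre transition state with retention at C12 and forms C12–C16; the closest known reaction type is the dirhodium tetracarboxylate-catalysed intramolecular 1,5 C–H insertion of α-diazo ketones to cyclopentanones. Ring D closes in the five-membered (1,5) mode, the kinetically preferred ring size for such carbenoids, so the six-membered alternative through the isopropyl methine should not compete. The trans C/D fusion and the quaternary C19 are not created here: the acyl group is equatorial on C19 and the isobutyl group equatorial on C11 of a chair locked by the trans-fused ring B, so the two reacting termini are held gauche and cannot epimerise. The one new stereocentre, C12, is controlled by the chair-like transition state in which the isopropyl group lies pseudo-equatorial and points away from the C10 methylene, which should place isopropyl trans to C10 as in the target. Site selectivity is needed against the C10–H and C22–H bonds, the isopropyl methine and the C6=C7 alkene: the axial hydrogens on C10 and C22 cannot be reached by an equatorial acyl group, C22–H is further deactivated by the C2 carbonyl, and the tetrasubstituted alkene is remote and hindered. Slow addition at high dilution suppresses carbenoid dimerisation.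

Step 24
Reactants: 35 tetracyclic C2,C17-diketone (ring D closed; isopropyl on C12 trans to C10)
Product: 36 tetracyclic C17 ketone with C1=C2 exocyclic methylene
Conditions: Ph3PCH3Br, KOtBu, THF, 0 °C to rt (1.2 equiv of ylide)
Reagents that add atoms: methyltriphenylphosphonium bromide, C[P+](c1ccccc1)(c1ccccc1)c1ccccc1.[Br-]
Why: Wittig methylenation should occur at the C2 ketone, which has a methylene and a methine as neighbours, in preference to the C17 ketone, which is neopentyl and flanked by the axial C20 methyl. Any epimerisation at C22 under the basic conditions returns the trans-fused isomer.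

Step 25
Reactants: 36 tetracyclic C17 ketone with C1=C2 exocyclic methylene
Product: 37 target alcohol (C17 hydroxyl cis to the C20 methyl)
Conditions: NaBH4, MeOH, 0 °C
Reagents that add atoms: none
Why: Borohydride should attack the cyclopentanone from the face opposite the angular C20 methyl, as in trans-hydrindanones with an adjacent quaternary methyl, which puts the hydroxyl cis to C20; neither alkene is affected.

## Compound list

1 | but-3-en-2-one | C=CC(C)=O | starting material
2 | 2-(tert-butyldimethylsilyloxy)buta-1,3-diene | C=CC(=C)O[Si](C)(C)C(C)(C)C | intermediate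
3 | 3-methylbutanal | CC(C)CC=O | starting material
4 | 2-(triphenylphosphoranylidene)propanal | CC(C=O)=P(c1ccccc1)(c1ccccc1)c1ccccc1 | starting material
5 | (E)-2,5-dimethylhex-2-enal | O=C/C(C)=C/CC(C)C | intermediate
6 | (1R,6R)-4-(tert-butyldimethylsilyloxy)-1-methyl-6-(2-methylpropyl)cyclohex-3-ene-1-carbaldehyde | O=C[C@]1(C)CC=C(O[Si](C)(C)C(C)(C)C)C[C@H]1CC(C)C | intermediate
7 | [(1R,6R)-4-(tert-butyldimethylsilyloxy)-1-methyl-6-(2-methylpropyl)cyclohex-3-en-1-yl]methanol | OC[C@]1(C)CC=C(O[Si](C)(C)C(C)(C)C)C[C@H]1CC(C)C | intermediate
8 | tert-butyl{[(1R,6R)-4-(tert-butyldimethylsilyloxy)-1-methyl-6-(2-methylpropyl)cyclohex-3-en-1-yl]methoxy}dimethylsilane | CC(C)(C)[Si](C)(C)OC[C@]1(C)CC=C(O[Si](C)(C)C(C)(C)C)C[C@H]1CC(C)C | intermediate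
9 | 3-methylcyclopent-2-en-1-one | CC1=CC(=O)CC1 | starting material
10 | 2-iodo-3-methylcyclopent-2-en-1-one | CC1=C(I)C(=O)CC1 | intermediate
11 | 2-vinyl-1,3-dioxolane | C=CC1OCCO1 | starting material
12 | 9-[2-(1,3-dioxolan-2-yl)ethyl]-9-borabicyclo[3.3.1]nonane | C1CC2CCCC(C1)B2CCC1OCCO1 | intermediate
13 | 2-[2-(1,3-dioxolan-2-yl)ethyl]-3-methylcyclopent-2-en-1-one | CC1=C(CCC2OCCO2)C(=O)CC1 | intermediate
14 | (S)-2-[2-(1,3-dioxolan-2-yl)ethyl]-3-methylcyclopent-2-en-1-ol | O[C@H]1CCC(C)=C1CCC1OCCO1 | intermediate
15 | (1S,2S,3S)-2-[2-(1,3-dioxolan-2-yl)ethyl]-3-methylcyclopentan-1-ol | O[C@H]1CC[C@H](C)[C@@H]1CCC1OCCO1 | intermediate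
16 | 2-{2-[(1S,2S,5S)-2-(benzyloxy)-5-methylcyclopentyl]ethyl}-1,3-dioxolane | c1ccccc1CO[C@H]1CC[C@H](C)[C@@H]1CCC1OCCO1 | intermediate
17 | 3-[(1S,2S,5S)-2-(benzyloxy)-5-methylcyclopentyl]propanal | c1ccccc1CO[C@H]1CC[C@H](C)[C@@H]1CCC=O | intermediate
18 | (2R,4R,5R)-2-{3-[(1S,2S,5S)-2-(benzyloxy)-5-methylcyclopentyl]-1-hydroxypropyl}-4-[(tert-butyldimethylsilyloxy)methyl]-4-methyl-5-(2-methylpropyl)cyclohexan-1-one, both carbinol epimers at C2 | CC(C)(C)[Si](C)(C)OC[C@]1(C)C[C@H](C(O)CC[C@H]2[C@@H](C)CC[C@@H]2OCc2ccccc2)C(=O)C[C@H]1CC(C)C | intermediate
19 | (2R,4R,5R)-2-{3-[(1S,2S,5S)-2-(benzyloxy)-5-methylcyclopentyl]-1-(tert-butyldimethylsilyloxy)propyl}-4-[(tert-butyldimethylsilyloxy)methyl]-4-methyl-5-(2-methylpropyl)cyclohexan-1-one, both C2 epimers | CC(C)(C)[Si](C)(C)OC[C@]1(C)C[C@H](C(O[Si](C)(C)C(C)(C)C)CC[C@H]2[C@@H](C)CC[C@@H]2OCc2ccccc2)C(=O)C[C@H]1CC(C)C | intermediate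
20 | enol triflate of 19 with C9(OTf)=C10, all stereocentres as in 19 | CC(C)(C)[Si](C)(C)OC[C@]1(C)C[C@H](C(O[Si](C)(C)C(C)(C)C)CC[C@H]2[C@@H](C)CC[C@@H]2OCc2ccccc2)C(OS(=O)(=O)C(F)(F)F)=C[C@H]1CC(C)C | intermediate
21 | tributyl(1-ethoxyvinyl)stannane | CCCC[Sn](CCCC)(CCCC)C(=C)OCC | starting material
22 | 2-ethoxydiene from 20 (1-ethoxyvinyl group on C9, C9=C10) | CC(C)(C)[Si](C)(C)OC[C@]1(C)C[C@H](C(O[Si](C)(C)C(C)(C)C)CC[C@H]2[C@@H](C)CC[C@@H]2OCc2ccccc2)C(C(=C)OCC)=C[C@H]1CC(C)C | intermediate
23 | enone with acetyl (C7, C8) on C9 and C9=C10, other centres as in 19 | CC(C)(C)[Si](C)(C)OC[C@]1(C)C[C@H](C(O[Si](C)(C)C(C)(C)C)CC[C@H]2[C@@H](C)CC[C@@H]2OCc2ccccc2)C(C(C)=O)=C[C@H]1CC(C)C | intermediate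
24 | saturated methyl ketone with free C6 hydroxyl, mixture of C9 epimers | CC(C)(C)[Si](C)(C)OC[C@]1(C)C[C@H](C(O[Si](C)(C)C(C)(C)C)CC[C@H]2[C@@H](C)CC[C@@H]2O)C(C(C)=O)C[C@H]1CC(C)C | intermediate
25 | methyl ketone with equatorial acetyl on C9 (trans to the C22 chain, cis to C20) and free C6 hydroxyl | CC(C)(C)[Si](C)(C)OC[C@]1(C)C[C@H](C(O[Si](C)(C)C(C)(C)C)CC[C@H]2[C@@H](C)CC[C@@H]2O)[C@@H](C(C)=O)C[C@H]1CC(C)C | intermediate
26 | 1,8-diketone: C6 cyclopentanone (C4 branch and C26 methyl cis) and C7 methyl ketone on C9 | CC(C)(C)[Si](C)(C)OC[C@]1(C)C[C@H](C(O[Si](C)(C)C(C)(C)C)CC[C@H]2[C@@H](C)CCC2=O)[C@@H](C(C)=O)C[C@H]1CC(C)C | intermediate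
27 | ABC tricycle with C6=C7 in ring B, tert-butyldimethylsilyl ethers on O at C2 (both epimers) and on O at C17 | CC(C)(C)[Si](C)(C)OC1CC[C@@H]2/C(=C(/C)[C@H]3C[C@@H](CC(C)C)[C@](C)(CO[Si](C)(C)C(C)(C)C)C[C@H]13)CC[C@@H]2C | intermediate
28 | ABC-ring diol, hydroxyls on C2 (both epimers) and C17 | OC1CC[C@@H]2/C(=C(/C)[C@H]3C[C@@H](CC(C)C)[C@](C)(CO)C[C@H]13)CC[C@@H]2C | intermediate
29 | ABC-ring keto aldehyde (C2 ketone, C17 aldehyde) | O=C1CC[C@@H]2/C(=C(/C)[C@H]3C[C@@H](CC(C)C)[C@](C)(C=O)C[C@H]13)CC[C@@H]2C | intermediate
30 | ABC-ring keto acid (C2 ketone, C17 carboxylic acid) | O=C1CC[C@@H]2/C(=C(/C)[C@H]3C[C@@H](CC(C)C)[C@](C)(C(=O)O)C[C@H]13)CC[C@@H]2C | intermediate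
31 | (trimethylsilyl)diazomethane | C[Si](C)(C)C=[N+]=[N-] | starting material
32 | ABC-ring acid chloride (C17 acyl chloride, C2 ketone) | O=C1CC[C@@H]2/C(=C(/C)[C@H]3C[C@@H](CC(C)C)[C@](C)(C(=O)Cl)C[C@H]13)CC[C@@H]2C | intermediate
33 | ABC-ring α-(trimethylsilyl)diazoketone | O=C1CC[C@@H]2/C(=C(/C)[C@H]3C[C@@H](CC(C)C)[C@](C)(C(=O)C(=[N+]=[N-])[Si](C)(C)C)C[C@H]13)CC[C@@H]2C | intermediate
34 | ABC-ring diazoketone (diazoacetyl on C19, isobutyl on C11, C2 ketone) | O=C1CC[C@@H]2/C(=C(/C)[C@H]3C[C@@H](CC(C)C)[C@](C)(C(=O)C=[N+]=[N-])C[C@H]13)CC[C@@H]2C | intermediate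
35 | tetracyclic C2,C17-diketone (isopropyl on C12 trans to C10) | O=C1CC[C@@H]2/C(=C(/C)[C@H]3C[C@H]4[C@H](C(C)C)CC(=O)[C@]4(C)C[C@H]13)CC[C@@H]2C | intermediate
36 | tetracyclic C17 ketone with C1=C2 exocyclic methylene | C=C1CC[C@@H]2/C(=C(/C)[C@H]3C[C@H]4[C@H](C(C)C)CC(=O)[C@]4(C)C[C@H]13)CC[C@@H]2C | intermediate
37 | CNP0510481.1, tetracyclic C17 alcohol | C=C1CC[C@@H]2/C(=C(/C)[C@H]3C[C@H]4[C@H](C(C)C)C[C@@H](O)[C@]4(C)C[C@H]13)CC[C@@H]2C | target

## Step count and uncertain steps

Total step count: 25 steps. Longest linear sequence: 20 steps (steps 6–11 from 9, then steps 12–25). The ring C branch (steps 1–5) joins at step 12.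

**Step 23 (key step).**
- What may go wrong: carbenoid dimerisation or Wolff-type rearrangement in place of insertion; insertion at the isopropyl methine; poor discrimination between the two diastereotopic C12–H bonds, which would erode the C12 configuration.
- Fallback: it sets out from keto acid 30 and returns at 35. The acid chloride 32 is chain-extended with the magnesium enolate of potassium methyl malonate (MgCl2, Et3N) to the β-keto ester F1. Diazo transfer with 4-acetamidobenzenesulfonyl azide and Et3N gives the α-diazo-β-keto ester F2. Its less reactive, more selective acceptor/acceptor carbenoid (Rh2(OAc)4, CH2Cl2) closes ring D by the same 1,5 insertion to the tetracyclic β-keto ester F3. Demethoxycarbonylation (LiCl, wet DMSO, heat) then gives 35.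

**Step 18.**
- What may go wrong: epimerisation at C5 α to the C6 ketone under the Lewis-acidic titanium conditions at reflux; intermolecular coupling; arrest at the pinacol stage.
- Fallback: it sets out from 26 and returns at 27. Pinacol coupling at room temperature (TiCl3(DME)1.5, Zn–Cu couple, DME, 25 °C) gives the ring B cis-diol F4. Thiophosgene and DMAP convert it to the cyclic thionocarbonate F5. Corey–Winter elimination with 1,3-dimethyl-2-phenyl-1,3,2-diazaphospholidine gives 27 by stereospecific syn extrusion.

**Step 3.**
- What may go wrong: slow cycloaddition of the trisubstituted enal; competing Mukaiyama-type addition of the enol silane to the activated aldehyde; insufficient or reversed enantioselection.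
- Fallback: it sets out from 2 and 5 and returns at 7. Cycloaddition with the racemic catalyst gives 6 together with its mirror image F6. Reduction as in step 4 gives 7 together with its mirror image F7. Chromatography on a chiral stationary phase separates 7 from F7.

**Step 24.**
- What may go wrong: competing methylenation at C17, or enolisation that stalls the reaction, since both ketones are hindered.
- Fallback: it sets out from 35 and returns at 37, with the order of the last two operations reversed. NaBH4 at −40 °C should reduce the cyclopentanone C17 faster than the medium-ring ketone C2, giving the hydroxy ketone F8. Methylenation of the single remaining ketone with Cp2TiMe2 (toluene, 65 °C) gives 37.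

## Further compounds

F1 | step 23 | ABC-ring β-keto ester (methyl 3-oxopropanoate unit on C19, C2 ketone) | O=C1CC[C@@H]2/C(=C(/C)[C@H]3C[C@@H](CC(C)C)[C@](C)(C(=O)CC(=O)OC)C[C@H]13)CC[C@@H]2C
F2 | step 23 | ABC-ring α-diazo-β-keto ester | O=C1CC[C@@H]2/C(=C(/C)[C@H]3C[C@@H](CC(C)C)[C@](C)(C(=O)C(=[N+]=[N-])C(=O)OC)C[C@H]13)CC[C@@H]2C
F3 | step 23 | tetracyclic β-keto ester (methoxycarbonyl on C16, C17 and C2 ketones) | O=C1CC[C@@H]2/C(=C(/C)[C@H]3C[C@H]4[C@H](C(C)C)C(C(=O)OC)C(=O)[C@]4(C)C[C@H]13)CC[C@@H]2C
F4 | step 18 | ABC-ring C6,C7-diol (pinacol; silyl ethers on O at C2 and C17) | CC(C)(C)[Si](C)(C)OC1CC[C@@H]2C(O)(C(C)(O)[C@H]3C[C@@H](CC(C)C)[C@](C)(CO[Si](C)(C)C(C)(C)C)C[C@H]13)CC[C@@H]2C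
F5 | step 18 | cyclic thionocarbonate of the C6,C7-diol | CC(C)(C)[Si](C)(C)OC1CC[C@@H]2C3(OC(=S)OC3(C)[C@H]4C[C@@H](CC(C)C)[C@](C)(CO[Si](C)(C)C(C)(C)C)C[C@H]14)CC[C@@H]2C
F6 | step 3 | (1S,6S)-4-(tert-butyldimethylsilyloxy)-1-methyl-6-(2-methylpropyl)cyclohex-3-ene-1-carbaldehyde | O=C[C@@]1(C)CC=C(O[Si](C)(C)C(C)(C)C)C[C@@H]1CC(C)C
F7 | step 3 | [(1S,6S)-4-(tert-butyldimethylsilyloxy)-1-methyl-6-(2-methylpropyl)cyclohex-3-en-1-yl]methanol | OC[C@@]1(C)CC=C(O[Si](C)(C)C(C)(C)C)C[C@@H]1CC(C)C
F8 | step 24 | tetracyclic C17 alcohol with C2 ketone | O=C1CC[C@@H]2/C(=C(/C)[C@H]3C[C@H]4[C@H](C(C)C)C[C@@H](O)[C@]4(C)C[C@H]13)CC[C@@H]2C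
A1 | alternative 1 | AB-ring cyclooctenone (C2 ketone, 4-methoxybenzyl ether on C10) | O=C1CC[C@@H]2/C(=C(/C)[C@@H](COCc3ccc(OC)cc3)C1)CC[C@@H]2C
A2 | alternative 2 | tetracyclic C4 alcohol with C1=C2 methylene (silyl ether on O at C17) | C=C1C[C@@H](O)[C@@H]2/C(=C(/C)[C@H]3C[C@H]4[C@H](C(C)C)C[C@@H](O[Si](C)(C)C(C)(C)C)[C@]4(C)C[C@H]13)CC[C@@H]2C
A3 | alternative 3 | tetracyclic C2 ketone (silyl ether on O at C17) | O=C1CC[C@@H]2/C(=C(/C)[C@H]3C[C@H]4[C@H](C(C)C)C[C@@H](O[Si](C)(C)C(C)(C)C)[C@]4(C)C[C@H]13)CC[C@@H]2C
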